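**Retrosynthetic overview**
- Feature: in the ten-membered carbocycle C1–C10 the 3(2H)-furanone (O–C3=C2–C1(=O)–C10) is a masked C1/C3 1,3-diketone and C10 is quaternary, so C1–C2 is an aldol bond between the enolate of a C3 ketone (hydrogens only at C2) and a C1 aldehyde that cannot enolise.
- Key disconnection: C1–C2 by SmI2 Reformatsky-type macrocyclisation of a bromomethyl Z-enone aldehyde; afterwards oxidation to the 1,3-diketone, transannular O10→C3 cyclodehydration to the furanone, C8 tiglate and desilylation.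
- Precursor: C3–C4 by Stille coupling on a Z-iodoalkene; C7–C8 by zinc Barbier addition of a 3-(bromomethyl)butenolide (C6 from Sharpless kinetic resolution, ring by metathesis) to a β-hydroxy aldehyde from (S)-2-methylglycidol (C10). This sets the 6,7-trans lactone and the 7,8-anti carbinol in one step and leaves an 8,10-diol for the acetonide.
- Ring order: lactone ring (as butenolide) → dioxane acetonide → ten-membered carbocycle → furanone.

Key step: step 17

Remark: germacrane numbering (C1–C15) is used for all intermediates; the CIP label of C6 is S while C4 carries iodine and R once C4 carries carbon, with no change in spatial arrangement.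
Remark: (S)-2-methylglycidol is assumed to be purchased; it is the Sharpless epoxidation product of 2-methylprop-2-en-1-ol in the L-(+)-tartrate series.

Step 1
Reactants: 1 but-2-yne-1,4-diol
Product: 2 4-[(tert-butyldiphenylsilyl)oxy]but-2-yn-1-ol
Conditions: 1 (3 equiv), TBDPSCl, imidazole, DMF, 0 °C → rt
Reagents that add atoms: tert-butyl(chloro)diphenylsilane, CC(C)(C)[Si](Cl)(c1ccccc1)c1ccccc1
Why: Statistical monosilylation of the symmetrical diol used in excess, with TBDPS chosen because this primary silyl ether must outlast the aqueous acid of step 19.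

Step 2
Reactants: 2 4-[(tert-butyldiphenylsilyl)oxy]but-2-yn-1-ol
Product: 4 (Z)-4-[(tert-butyldiphenylsilyl)oxy]-3-iodobut-2-en-1-ol, via cyclic alkenylalanate 3 (not isolated)
Conditions: NaAlH2(OCH2CH2OMe)2, THF, 0 °C; then I2, THF, −78 °C → 0 °C
Reagents that add atoms: iodine, II
Why: Hydroxyl-directed trans-hydroalumination of the propargylic alcohol puts hydride on C5 and aluminium on C4 in a five-membered alanate, and iodinolysis with retention should give the Z-iodoalkene with iodine cis to C6 (Corey-type hydroalumination–iodination).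

Step 3
Reactants: 4 (Z)-4-[(tert-butyldiphenylsilyl)oxy]-3-iodobut-2-en-1-ol
Product: 5 (Z)-4-[(tert-butyldiphenylsilyl)oxy]-3-iodobut-2-enal
Conditions: MnO2, CH2Cl2, rt, dark
Reagents that add atoms: none
Why: Neutral heterogeneous allylic oxidation with MnO2 should give the enal without Z/E isomerisation.

Step 4
Reactants: 5 (Z)-4-[(tert-butyldiphenylsilyl)oxy]-3-iodobut-2-enal; 6 vinylmagnesium bromide
Product: 7 rac-(Z)-6-[(tert-butyldiphenylsilyl)oxy]-5-iodohexa-1,4-dien-3-ol
Conditions: CH2=CHMgBr, THF, −78 °C; aq. NH4Cl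
Reagents that add atoms: none
Why: Grignard 1,2-addition to the aldehyde at low temperature should give the racemic bis-allylic C6 carbinol and install C7 as a vinyl group.

Step 5
Reactants: 7 rac-(Z)-6-[(tert-butyldiphenylsilyl)oxy]-5-iodohexa-1,4-dien-3-ol
Product: 8 (3S,4Z)-6-[(tert-butyldiphenylsilyl)oxy]-5-iodohexa-1,4-dien-3-ol
Conditions: Ti(OiPr)4 (cat.), diisopropyl L-(+)-tartrate (cat.), t-BuOOH (0.6 equiv), 4 Å MS, CH2Cl2, −20 °C, to just past half conversion
Reagents that add atoms: none
Why: Sharpless kinetic resolution of a 1-alken-3-ol, in which the L-(+)-tartrate catalyst epoxidises the vinyl group of the (R)-enantiomer and should leave the (S)-carbinol (the same sense as recovery of (R)-oct-1-en-3-ol), the cis-substituted and deactivated iodoalkene staying untouched.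

Step 6
Reactants: 8 (3S,4Z)-6-[(tert-butyldiphenylsilyl)oxy]-5-iodohexa-1,4-dien-3-ol; 9 2-(bromomethyl)prop-2-enoic acid
Product: 11 (3S,4Z)-6-[(tert-butyldiphenylsilyl)oxy]-5-iodohexa-1,4-dien-3-yl 2-(bromomethyl)prop-2-enoate, via O-acylisourea 10 (not isolated)
Conditions: DCC, DMAP (cat.), CH2Cl2, 0 °C
Reagents that add atoms: none
Why: Steglich esterification at 0 °C with only catalytic DMAP should acylate the secondary alcohol with retention at C6 and without displacing the allylic bromide.

Step 7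
Reactants: 11 (3S,4Z)-6-[(tert-butyldiphenylsilyl)oxy]-5-iodohexa-1,4-dien-3-yl 2-(bromomethyl)prop-2-enoate
Product: 12 (5S)-3-(bromomethyl)-5-{(Z)-3-[(tert-butyldiphenylsilyl)oxy]-2-iodoprop-1-en-1-yl}furan-2(5H)-one
Conditions: second-generation Hoveyda–Grubbs catalyst RuCl2(H2IMes)(=CH-C6H4-2-OiPr) (5 mol%), CH2Cl2, 40 °C, 0.01 M
Reagents that add atoms: none
Why: Ring-closing metathesis between the acrylate and vinyl groups should close the butenolide (C7=C11) under neutral conditions that do not touch the trisubstituted iodoalkene or the acidic C6 hydrogen.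

Step 8
Reactants: 13 (S)-2-methylglycidol
Product: 14 (2R)-2-{[(4-methoxybenzyl)oxy]methyl}-2-methyloxirane
Conditions: NaH, 4-methoxybenzyl chloride, Bu4NI (cat.), THF/DMF, 0 °C → rt
Reagents that add atoms: 4-methoxybenzyl chloride, COc1ccc(CCl)cc1
Why: Williamson etherification protects the future C1 oxygen, and the fully substituted epoxide carbon rules out Payne rearrangement, so C10 keeps its configuration (the label changes only by priority).

Step 9
Reactants: 14 (2R)-2-{[(4-methoxybenzyl)oxy]methyl}-2-methyloxirane; 6 vinylmagnesium bromide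
Product: 15 (2R)-1-[(4-methoxybenzyl)oxy]-2-methylpent-4-en-2-ol
Conditions: CH2=CHMgBr, CuI (10 mol%), THF, −30 °C → 0 °C
Reagents that add atoms: none
Why: Copper-catalysed Grignard opening of the 2,2-disubstituted epoxide at its unsubstituted carbon should give the homoallylic tertiary alcohol without touching the C10 stereocentre.

Step 10
Reactants: 15 (2R)-1-[(4-methoxybenzyl)oxy]-2-methylpent-4-en-2-ol
Product: 17 (3R)-3-hydroxy-4-[(4-methoxybenzyl)oxy]-3-methylbutanal, via pentanetriol 16 (not isolated)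
Conditions: OsO4 (cat.), NaIO4, 2,6-lutidine, dioxane/H2O, rt; product used crude
Reagents that add atoms: sodium periodate, [Na+].[O-]I(=O)(=O)=O
Why: Lemieux–Johnson dihydroxylation and glycol cleavage should unveil the C8 aldehyde without the over-oxidation of the PMB arene that ozone could cause.

Step 11
Reactants: 12 (5S)-3-(bromomethyl)-5-{(Z)-3-[(tert-butyldiphenylsilyl)oxy]-2-iodoprop-1-en-1-yl}furan-2(5H)-one; 17 (3R)-3-hydroxy-4-[(4-methoxybenzyl)oxy]-3-methylbutanal
Product: 19 (4R,5S)-4-{(1S,3R)-1,3-dihydroxy-4-[(4-methoxybenzyl)oxy]-3-methylbutyl}-5-{(Z)-3-[(tert-butyldiphenylsilyl)oxy]-2-iodoprop-1-en-1-yl}-3-methylidenedihydrofuran-2(3H)-one, via allylzinc bromide 18 (not isolated)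
Conditions: Zn dust, THF/sat. aq. NH4Cl, 0 °C → rt
Reagents that add atoms: none
Why: Zinc Barbier allylation of the Dreiding–Schmidt type, in which allylzinc 18 attacks through C7 (SE2′) in a chair Zimmerman–Traxler transition state: C8 should bond to the butenolide face opposite the C6 alkenyl group (6,7-trans lactone), and the ring-locked E-allyl geometry with the aldehyde chain equatorial should give the 7,8-anti carbinol, so that C7 (R) and C8 (S) both follow from C6.

Step 12
Reactants: 19 the diol lactone of step 11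
Product: 20 (4R,5S)-4-[(4S,6R)-6-{[(4-methoxybenzyl)oxy]methyl}-2,2,6-trimethyl-1,3-dioxan-4-yl]-5-{(Z)-3-[(tert-butyldiphenylsilyl)oxy]-2-iodoprop-1-en-1-yl}-3-methylidenedihydrofuran-2(3H)-one
Conditions: 2-methoxypropene, PPTS (cat.), CH2Cl2, 0 °C
Reagents that add atoms: 2-methoxypropene, COC(C)=C
Why: Kinetic acetonide formation ties the secondary C8 and tertiary C10 hydroxyls into a 1,3-dioxane, which also blocks migration of the lactone to O8.

Step 13
Reactants: 20 the PMB ether acetonide of step 12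
Product: 21 (4R,5S)-4-[(4S,6R)-6-(hydroxymethyl)-2,2,6-trimethyl-1,3-dioxan-4-yl]-5-{(Z)-3-[(tert-butyldiphenylsilyl)oxy]-2-iodoprop-1-en-1-yl}-3-methylidenedihydrofuran-2(3H)-one
Conditions: DDQ, CH2Cl2/pH 7 buffer, 0 °C; carried on at once
Reagents that add atoms: none
Why: Buffered oxidative PMB cleavage frees the C1 alcohol under near-neutral conditions that should leave the acetonide, silyl ether and iodoalkene alone.

Step 14
Reactants: 21 the primary alcohol of step 13
Product: 22 (4R,6S)-6-[(2S,3R)-2-{(Z)-3-[(tert-butyldiphenylsilyl)oxy]-2-iodoprop-1-en-1-yl}-4-methylidene-5-oxotetrahydrofuran-3-yl]-2,2,4-trimethyl-1,3-dioxane-4-carbaldehyde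
Conditions: Dess–Martin periodinane, NaHCO3, CH2Cl2, 0 °C → rt
Reagents that add atoms: none
Why: Buffered Dess–Martin oxidation of the neopentyl-type alcohol should give the C1 aldehyde, which has no α-hydrogen and so cannot epimerise or enolise.

Step 15
Reactants: 22 the iodoalkenyl aldehyde of step 14; 23 tributyl(1-ethoxyvinyl)tin
Product: 24 (4R,6S)-6-[(2R,3R)-2-{(Z)-2-{[(tert-butyldiphenylsilyl)oxy]methyl}-3-ethoxybuta-1,3-dien-1-yl}-4-methylidene-5-oxotetrahydrofuran-3-yl]-2,2,4-trimethyl-1,3-dioxane-4-carbaldehyde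
Conditions: Pd2(dba)3 (cat.), AsPh3, CuI (cat.), DMF, 40 °C; chromatography on Et3N-deactivated silica
Reagents that add atoms: none
Why: Stille coupling (oxidative addition of zerovalent palladium into the C4–iodine bond, transmetallation, reductive elimination) should form C3–C4 with retention of the alkene geometry, placing C3 cis to C6 under fluoride-free, non-basic conditions.

Step 16
Reactants: 24 the 2-ethoxydiene of step 15
Product: 25 (4R,6S)-6-[(2R,3R)-2-{(Z)-4-bromo-2-{[(tert-butyldiphenylsilyl)oxy]methyl}-3-oxobut-1-en-1-yl}-4-methylidene-5-oxotetrahydrofuran-3-yl]-2,2,4-trimethyl-1,3-dioxane-4-carbaldehyde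
Conditions: NBS, THF/H2O, 0 °C
Reagents that add atoms: N-bromosuccinimide, O=C1CCC(=O)N1Br; water, O
Why: Electrophilic bromination of the electron-rich enol ether at C2 and hydrolysis of the resulting oxocarbenium ion should give the bromomethyl ketone regiospecifically, the electron-poor alkenes being inert to NBS.

Step 17
Reactants: 25 the bromomethyl Z-enone aldehyde of step 16
Product: 27 ten-membered β-hydroxy ketone acetonide (1RS,6R,7R,8S,10R), via samarium enolate 26 (not isolated)
Conditions: SmI2 (2.2 equiv, 0.1 M in THF) added slowly to 25 (0.002 M in THF), −78 °C; sat. aq. NH4Cl at −78 °C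
Reagents that add atoms: none
Why: Two single-electron transfers from divalent samarium cleave the C2–Br bond and give the trivalent samarium enolate 26, regiospecifically at C2 because C4 carries no hydrogen, and this enolate adds to the C1 aldehyde through a samarium-chelated cyclic transition state, an intramolecular Reformatsky-type aldol whose SmI2 variant is known to close medium and large rings. The ten-membered carbocycle C1–C10 is closed by a 10-exo-trig enolate addition (enolexo mode), the Z-C4=C5 alkene, the trans-fused lactone at C6/C7 and the dioxane at C8–C10 removing most of the freely rotating bonds between C2 and C1. The new C1 carbinol centre is not controlled and need not be, since both epimers are oxidised in step 18. The selectivity needed is chemoselectivity: the α-bromo ketone is reduced far faster than the enone, the aldehyde or the α-methylene lactone at −78 °C, and slow addition of just over two equivalents leaves no excess reductant for these groups or for reductive loss of the γ-acyloxy group. The aldehyde sits on quaternary C10 and cannot enolise, so no proton transfer quenches the enolate, and high dilution suppresses intermolecular aldol reaction.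

Step 18
Reactants: 27 ten-membered β-hydroxy ketone acetonide (both C1 epimers)
Product: 28 ten-membered 1,3-diketone acetonide (6R,7R,8S,10R)
Conditions: Dess–Martin periodinane, NaHCO3, CH2Cl2, 0 °C → rt
Reagents that add atoms: none
Why: Buffered Dess–Martin oxidation of a β-hydroxy ketone should give the C1/C3 1,3-diketone from both epimers without dehydration.

Step 19
Reactants: 28 ten-membered 1,3-diketone acetonide
Product: 30 15-O-(tert-butyldiphenylsilyl)-8-O-destigloyllychnophorolide B, via dihydroxy diketone 29 (not isolated)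
Conditions: 1 M aq. HCl, THF, rt
Reagents that add atoms: none
Why: Acid hydrolysis of the acetonide frees the tertiary C10 hydroxyl, which should add across the ring to the C3 carbonyl (5-exo-trig hemiketal) and lose water to give the vinylogous ester, the known cyclodehydration of α′-hydroxy 1,3-diketones to 3(2H)-furanones, while the TBDPS ether survives dilute acid.

Step 20
Reactants: 30 15-O-(tert-butyldiphenylsilyl)-8-O-destigloyllychnophorolide B; 31 tiglic acid
Product: 33 15-O-(tert-butyldiphenylsilyl)lychnophorolide B, via mixed anhydride 32 (not isolated)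
Conditions: 31, 2,4,6-trichlorobenzoyl chloride, Et3N, THF, rt; then 30, DMAP, toluene, rt → 40 °C
Reagents that add atoms: none
Why: Yamaguchi esterification is the usual method for acylating hindered secondary alcohols with sluggish α,β-unsaturated acids, and the C8 hydroxyl is the only free one.

Step 21
Reactants: 33 15-O-(tert-butyldiphenylsilyl)lychnophorolide B
Product: 34 lychnophorolide B
Conditions: HF·pyridine, pyridine, THF, 0 °C → rt
Reagents that add atoms: none
Why: Buffered fluoride cleavage of the primary TBDPS ether should release the C15 alcohol without harming the tiglate, the α-methylene lactone or the furanone.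

**Compound list**
1 | but-2-yne-1,4-diol | OCC#CCO | starting material
2 | 4-[(tert-butyldiphenylsilyl)oxy]but-2-yn-1-ol | OCC#CCO[Si](c1ccccc1)(c1ccccc1)C(C)(C)C | intermediate
3 | sodium cyclic alkenylalanate, 2,2-bis(2-methoxyethoxy)-3-{[(tert-butyldiphenylsilyl)oxy]methyl}-2,5-dihydro-1,2-oxaluminol-2-uide | [Na+].COCCO[Al-]1(OCCOC)OCC=C1CO[Si](c1ccccc1)(c1ccccc1)C(C)(C)C | intermediate
4 | (Z)-4-[(tert-butyldiphenylsilyl)oxy]-3-iodobut-2-en-1-ol | OC/C=C(/CO[Si](c1ccccc1)(c1ccccc1)C(C)(C)C)I | intermediate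
5 | (Z)-4-[(tert-butyldiphenylsilyl)oxy]-3-iodobut-2-enal | O=C/C=C(/CO[Si](c1ccccc1)(c1ccccc1)C(C)(C)C)I | intermediate
6 | vinylmagnesium bromide | C=C[Mg]Br | starting material
7 | rac-(Z)-6-[(tert-butyldiphenylsilyl)oxy]-5-iodohexa-1,4-dien-3-ol | C=CC(O)/C=C(/CO[Si](c1ccccc1)(c1ccccc1)C(C)(C)C)I | intermediate
8 | (3S,4Z)-6-[(tert-butyldiphenylsilyl)oxy]-5-iodohexa-1,4-dien-3-ol | C=C[C@H](O)/C=C(/CO[Si](c1ccccc1)(c1ccccc1)C(C)(C)C)I | intermediate
9 | 2-(bromomethyl)prop-2-enoic acid | C=C(CBr)C(=O)O | starting material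
10 | O-acylisourea from 9 and DCC | C=C(CBr)C(=O)OC(=NC1CCCCC1)NC1CCCCC1 | intermediate
11 | (3S,4Z)-6-[(tert-butyldiphenylsilyl)oxy]-5-iodohexa-1,4-dien-3-yl 2-(bromomethyl)prop-2-enoate | C=C(CBr)C(=O)O[C@@H](C=C)/C=C(/CO[Si](c1ccccc1)(c1ccccc1)C(C)(C)C)I | intermediate
12 | (5S)-3-(bromomethyl)-5-{(Z)-3-[(tert-butyldiphenylsilyl)oxy]-2-iodoprop-1-en-1-yl}furan-2(5H)-one | O=C1O[C@H](/C=C(/CO[Si](c2ccccc2)(c2ccccc2)C(C)(C)C)I)C=C1CBr | intermediate
13 | (S)-2-methylglycidol, [(2S)-2-methyloxiran-2-yl]methanol | C[C@]1(CO)CO1 | starting material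
14 | (2R)-2-{[(4-methoxybenzyl)oxy]methyl}-2-methyloxirane | C[C@]1(COCc2ccc(OC)cc2)CO1 | intermediate
15 | (2R)-1-[(4-methoxybenzyl)oxy]-2-methylpent-4-en-2-ol | C=CC[C@@](C)(O)COCc1ccc(OC)cc1 | intermediate
16 | (4R)-5-[(4-methoxybenzyl)oxy]-4-methylpentane-1,2,4-triol, both C2 epimers | OCC(O)C[C@@](C)(O)COCc1ccc(OC)cc1 | intermediate
17 | (3R)-3-hydroxy-4-[(4-methoxybenzyl)oxy]-3-methylbutanal | O=CC[C@@](C)(O)COCc1ccc(OC)cc1 | intermediate
18 | allylzinc bromide of 12, zinc on the former CH2Br carbon | O=C1O[C@H](/C=C(/CO[Si](c2ccccc2)(c2ccccc2)C(C)(C)C)I)C=C1C[Zn]Br | intermediate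
19 | (4R,5S)-4-{(1S,3R)-1,3-dihydroxy-4-[(4-methoxybenzyl)oxy]-3-methylbutyl}-5-{(Z)-3-[(tert-butyldiphenylsilyl)oxy]-2-iodoprop-1-en-1-yl}-3-methylidenedihydrofuran-2(3H)-one (6S,7R,8S,10R) | C=C1C(=O)O[C@H](/C=C(/CO[Si](c2ccccc2)(c2ccccc2)C(C)(C)C)I)[C@H]1[C@@H](O)C[C@@](C)(O)COCc1ccc(OC)cc1 | intermediate
20 | (4R,5S)-4-[(4S,6R)-6-{[(4-methoxybenzyl)oxy]methyl}-2,2,6-trimethyl-1,3-dioxan-4-yl]-5-{(Z)-3-[(tert-butyldiphenylsilyl)oxy]-2-iodoprop-1-en-1-yl}-3-methylidenedihydrofuran-2(3H)-one | C=C1C(=O)O[C@H](/C=C(/CO[Si](c2ccccc2)(c2ccccc2)C(C)(C)C)I)[C@H]1[C@@H]2C[C@](C)(COCc3ccc(OC)cc3)OC(C)(C)O2 | intermediate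
21 | (4R,5S)-4-[(4S,6R)-6-(hydroxymethyl)-2,2,6-trimethyl-1,3-dioxan-4-yl]-5-{(Z)-3-[(tert-butyldiphenylsilyl)oxy]-2-iodoprop-1-en-1-yl}-3-methylidenedihydrofuran-2(3H)-one | C=C1C(=O)O[C@H](/C=C(/CO[Si](c2ccccc2)(c2ccccc2)C(C)(C)C)I)[C@H]1[C@@H]2C[C@](C)(CO)OC(C)(C)O2 | intermediate
22 | (4R,6S)-6-[(2S,3R)-2-{(Z)-3-[(tert-butyldiphenylsilyl)oxy]-2-iodoprop-1-en-1-yl}-4-methylidene-5-oxotetrahydrofuran-3-yl]-2,2,4-trimethyl-1,3-dioxane-4-carbaldehyde | C=C1C(=O)O[C@H](/C=C(/CO[Si](c2ccccc2)(c2ccccc2)C(C)(C)C)I)[C@H]1[C@@H]2C[C@](C)(C=O)OC(C)(C)O2 | intermediate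
23 | tributyl(1-ethoxyvinyl)tin | CCCC[Sn](CCCC)(CCCC)C(=C)OCC | starting material
24 | (4R,6S)-6-[(2R,3R)-2-{(Z)-2-{[(tert-butyldiphenylsilyl)oxy]methyl}-3-ethoxybuta-1,3-dien-1-yl}-4-methylidene-5-oxotetrahydrofuran-3-yl]-2,2,4-trimethyl-1,3-dioxane-4-carbaldehyde | C=C1C(=O)O[C@H](/C=C(/CO[Si](c2ccccc2)(c2ccccc2)C(C)(C)C)C(=C)OCC)[C@H]1[C@@H]2C[C@](C)(C=O)OC(C)(C)O2 | intermediate
25 | (4R,6S)-6-[(2R,3R)-2-{(Z)-4-bromo-2-{[(tert-butyldiphenylsilyl)oxy]methyl}-3-oxobut-1-en-1-yl}-4-methylidene-5-oxotetrahydrofuran-3-yl]-2,2,4-trimethyl-1,3-dioxane-4-carbaldehyde (key-step precursor) | C=C1C(=O)O[C@H](/C=C(/CO[Si](c2ccccc2)(c2ccccc2)C(C)(C)C)C(=O)CBr)[C@H]1[C@@H]2C[C@](C)(C=O)OC(C)(C)O2 | intermediate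
26 | diiodosamarium enolate of 25 (O–Sm on C3, C2=C3) | C=C1C(=O)O[C@H](/C=C(/CO[Si](c2ccccc2)(c2ccccc2)C(C)(C)C)C(=C)O[Sm](I)I)[C@H]1[C@@H]2C[C@](C)(C=O)OC(C)(C)O2 | intermediate
27 | ten-membered β-hydroxy ketone: carbocycle C1–C10 with C1 OH (both epimers), C3 ketone, (4Z)-alkene bearing CH2OTBDPS, 6,7-trans-fused α-methylene-γ-lactone and O8/O10 acetonide; (1RS,6R,7R,8S,10R) | C=C1C(=O)O[C@@H]2/C=C(/CO[Si](c3ccccc3)(c3ccccc3)C(C)(C)C)C(=O)CC(O)[C@@]3(C)C[C@H](OC(C)(C)O3)[C@@H]12 | intermediate
28 | ten-membered C1/C3 1,3-diketone acetonide, otherwise as 27; (6R,7R,8S,10R) | C=C1C(=O)O[C@@H]2/C=C(/CO[Si](c3ccccc3)(c3ccccc3)C(C)(C)C)C(=O)CC(=O)[C@@]3(C)C[C@H](OC(C)(C)O3)[C@@H]12 | intermediate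
29 | 8,10-dihydroxy 1,3-diketone (acetonide removed); (6R,7R,8S,10R) | C=C1C(=O)O[C@@H]2/C=C(/CO[Si](c3ccccc3)(c3ccccc3)C(C)(C)C)C(=O)CC(=O)[C@](C)(O)C[C@H](O)[C@@H]12 | intermediate
30 | 15-O-(tert-butyldiphenylsilyl)-8-O-destigloyllychnophorolide B (furanone closed, free C8 OH); (6R,7R,8S,10R) | C=C1C(=O)O[C@@H]2/C=C(/CO[Si](c4ccccc4)(c4ccccc4)C(C)(C)C)C3=CC(=O)[C@@](C)(C[C@H](O)[C@@H]12)O3 | intermediate
31 | tiglic acid, (E)-2-methylbut-2-enoic acid | C/C=C(\C)C(=O)O | starting material
32 | tiglic 2,4,6-trichlorobenzoic mixed anhydride | C/C=C(\C)C(=O)OC(=O)c1c(Cl)cc(Cl)cc1Cl | intermediate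
33 | 15-O-(tert-butyldiphenylsilyl)lychnophorolide B; (6R,7R,8S,10R) | C=C1C(=O)O[C@@H]2/C=C(/CO[Si](c4ccccc4)(c4ccccc4)C(C)(C)C)C3=CC(=O)[C@@](C)(C[C@H](OC(=O)/C(C)=C/C)[C@@H]12)O3 | intermediate
34 | lychnophorolide B; (6R,7R,8S,10R) | C=C1C(=O)O[C@@H]2/C=C(/CO)C3=CC(=O)[C@@](C)(C[C@H](OC(=O)/C(C)=C/C)[C@@H]12)O3 | target

**Totals**
Total step count: 21. Longest linear sequence: 18 steps (steps 1–7 and 11–21, from but-2-yne-1,4-diol).

**Steps most likely to fail**

Step 17 (macrocyclisation). The samarium enolate may be protonated before it finds the aldehyde (giving the methyl ketone), intermolecular aldol addition may outrun closure of the strained ten-membered ring, or excess reductant may attack the γ-acyloxy enone. The fallback keeps the C1–C2 aldol closure but drops the reductive enolate generation. It sets out from enol ether 24: mild hydrolysis (PPTS, wet acetone, 0 °C) should give the methyl ketone F1, which can enolise only at C2. Bu2BOTf and iPr2NEt are then added to dilute F1 in CH2Cl2 at −78 °C to form the dibutylboron enolate F2, which should close onto the C1 aldehyde in an intramolecular boron-mediated aldol reaction. Work-up with pH 7 buffer and methanol returns to the route at 27.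

Step 11 (Barbier coupling). Protonolysis of the allylzinc by water, loose facial control at the aldehyde (C8 epimers) or migration of the lactone to the new C8 hydroxyl in the aqueous medium may erode the step. The fallback replaces the aqueous Barbier by an anhydrous Nozaki–Hiyama allylation with a preformed reagent. It sets out from bromide 12: divalent chromium chloride CrCl2 in dry THF should give the trivalent allylchromium dichloride F3, which is then treated with aldehyde 17. The aprotic medium and the tight chair transition state should give the same 6,7-trans, 7,8-anti adduct, and the iodoalkene is inert without a nickel co-catalyst. It returns to the route at 19.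

Step 20 (late tigloylation). Acylation of the hindered C8 hydroxyl by the deactivated α,β-unsaturated acyl donor may be slow, leaving time for base-mediated conjugate addition of the free hydroxyl to C5 or isomerisation of the α-methylene lactone. The fallback builds the tiglate on the ester instead of delivering it. It sets out from alcohol 30: esterification with the unhindered 2-(diethoxyphosphoryl)propanoic acid (DCC, DMAP cat., CH2Cl2) should give the phosphonate ester F4. A Masamune–Roush Horner–Wadsworth–Emmons reaction with acetaldehyde (LiCl, iPr2NEt, MeCN) should then form the (E)-2-methylbut-2-enoate. It returns to the route at 33.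

**Further compounds**
F1 | step 17 | methyl ketone corresponding to 25 (C2 as CH3), (4R,6S)-6-[(2R,3R)-2-{(Z)-2-{[(tert-butyldiphenylsilyl)oxy]methyl}-3-oxobut-1-en-1-yl}-4-methylidene-5-oxotetrahydrofuran-3-yl]-2,2,4-trimethyl-1,3-dioxane-4-carbaldehyde | C=C1C(=O)O[C@H](/C=C(/CO[Si](c2ccccc2)(c2ccccc2)C(C)(C)C)C(C)=O)[C@H]1[C@@H]2C[C@](C)(C=O)OC(C)(C)O2
F2 | step 17 | dibutylboron enolate of F1 (O–B on C3, C2=C3) | C=C1C(=O)O[C@H](/C=C(/CO[Si](c2ccccc2)(c2ccccc2)C(C)(C)C)C(=C)OB(CCCC)CCCC)[C@H]1[C@@H]2C[C@](C)(C=O)OC(C)(C)O2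
F3 | step 11 | allylchromium dichloride of 12, chromium on the former CH2Br carbon | O=C1O[C@H](/C=C(/CO[Si](c2ccccc2)(c2ccccc2)C(C)(C)C)I)C=C1C[Cr](Cl)Cl
F4 | step 20 | 8-O-[2-(diethoxyphosphoryl)propanoyl] ester of 30 (phosphonate α-carbon as a mixture) | C=C1C(=O)O[C@@H]2/C=C(/CO[Si](c4ccccc4)(c4ccccc4)C(C)(C)C)C3=CC(=O)[C@@](C)(C[C@H](OC(=O)C(C)P(=O)(OCC)OCC)[C@@H]12)O3
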